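**Retrosynthetic overview**
1. Phylloflavan ⇒ its hexa-O-benzyl ether (all six phenols masked, one final hydrogenolysis).
2. Hexa-O-benzyl ether ⇒ 5,7,3',4'-tetra-O-benzyl-(+)-catechin + (E)-5-[3,4-bis(benzyloxy)phenyl]pent-2-enal + one oxygen atom. A single carbene-catalysed step makes the carbinol C–O bond (setting 3S) and the ester C–O bond; no C–C bond is formed there.
3. Enal ⇒ 4-[3,4-bis(benzyloxy)phenyl]but-1-ene + crotonaldehyde (cross-metathesis); butene ⇒ 3,4-bis(benzyloxy)benzyl chloride + allylmagnesium bromide.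
4. Tetra-O-benzylcatechin ⇒ (+)-catechin. No ring is built: ring C (the pyran) and aromatic rings A and B come intact from catechin, with both flavan stereocentres.

Assumption: the SMILES is read as drawn, i.e. the flavan unit is (2R,3S) (2,3-trans, as in (+)-catechin) and the side-chain carbinol is (3S).
Assumption: one enantiomer of the triazolium precatalyst is taken to deliver oxygen to the Si face of C3 of the enal (giving 3S); both are equally available, and the one to use is assigned by a first run.

**Step 1**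
Reactants: 1 (+)-catechin
Product: 2 5,7,3',4'-tetra-O-benzyl-(+)-catechin
Conditions: BnBr (4.2 equiv), K2CO3 (4.5 equiv), DMF, 0 °C to rt, N2
Reagents that add atoms: benzyl bromide, BrCc1ccccc1
Why: Williamson ether synthesis; carbonate ionises only the four phenols, so the secondary alcohol stays free, and the mild base and low temperature leave C2 and C3 untouched.

**Step 2**
Reactants: 3 3,4-bis(benzyloxy)benzyl chloride; 4 allylmagnesium bromide
Product: 5 4-(but-3-en-1-yl)-1,2-bis(benzyloxy)benzene
Conditions: 4 (1.3 equiv, 1 M in Et2O), THF, 0 °C to rt; aq. NH4Cl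
Reagents that add atoms: none
Why: SN2 coupling of an allyl Grignard reagent with an activated, electron-rich benzylic chloride; aryl benzyl ethers are inert and no stereocentre is involved.

**Step 3**
Reactants: 5 4-(but-3-en-1-yl)-1,2-bis(benzyloxy)benzene; 6 crotonaldehyde
Product: 7 (E)-5-[3,4-bis(benzyloxy)phenyl]pent-2-enal
Conditions: 6 (5 equiv), second-generation Grubbs catalyst RuCl2(=CHPh)(PCy3)(H2IMes) (3 mol %), CH2Cl2, 40 °C
Reagents that add atoms: none
Why: Olefin cross-metathesis of a terminal alkene with an excess of an electron-poor enal partner gives the conjugated (E)-enal under thermodynamic control while propene escapes.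

**Step 4**
Reactants: 7 (E)-5-[3,4-bis(benzyloxy)phenyl]pent-2-enal; 2 5,7,3',4'-tetra-O-benzyl-(+)-catechin
Product: 9 hexa-O-benzylphylloflavan, via β-hydroxyacyl triazolium 8 (not isolated)
Conditions: 2 (2.5 equiv, excess recovered), 7 (1.0 equiv, added over 6 h), cis-2-(pentafluorophenyl)-5a,10b-dihydro-4H,6H-indeno[2,1-b][1,2,4]triazolo[4,3-d][1,4]oxazin-2-ium tetrafluoroborate (20 mol %, enantiomer as required for the (3S) carbinol), 4-nitropyridine N-oxide (1.5 equiv), NaOAc (1.0 equiv), DMAP (20 mol %), 4 Å MS, PhMe, 23 °C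
Reagents that add atoms: 4-nitropyridine N-oxide, [O-][n+]1ccc(cc1)[N+](=O)[O-]
Why: Proposed new method: a three-component enantioselective β-hydroxylative esterification, in which the chiral carbene adds to the aldehyde of 7, the electron-rich adduct is oxidised by single-electron transfer to the nitroarene, and the radical pair recombines by C–O bond formation at C3 on the Si face set by the indane wall of the catalyst; N–O cleavage then releases 4-nitrosopyridine N-oxide and leaves acyl triazolium 8, whose DMAP/acetate-assisted acyl transfer to the C3 hydroxyl of 2 (in excess, to outcompete the hydroxyl of 8 and of 9) forms the ester C–O bond and frees the carbene, so both C–O bonds and the (3S) centre are made in one step, the catechin centres are untouched, and any (3R) epimer is a separable diastereomer; the closest known reaction type is the carbene-catalysed enantioselective β-hydroxylation of enals with nitroarene oxidants, run so far only in methanol to give methyl esters, together with carbene redox esterification of epoxy aldehydes, and the new element is capture by a stoichiometric, hindered, chiral secondary alcohol.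

**Step 5**
Reactants: 9 hexa-O-benzylphylloflavan
Product: 10 phylloflavan
Conditions: H2 (1 atm), Pd(OH)2/C (20 wt %), THF/MeOH 1:1, rt; filtration under Ar, Sephadex LH-20 (MeOH)
Reagents that add atoms: none
Why: Catalytic hydrogenolysis of the six aryl benzyl ethers, as in catechin gallate syntheses; the alkyl ester, the secondary alcohol, the pyran ring and all three stereocentres are unaffected.

**Compound list**
1 | (+)-catechin, (2R,3S)-2-(3,4-dihydroxyphenyl)-3,4-dihydro-2H-chromene-3,5,7-triol | O[C@H]1Cc2c(O)cc(O)cc2O[C@@H]1c1ccc(O)c(O)c1 | starting material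
2 | 5,7,3',4'-tetra-O-benzyl-(+)-catechin, (2R,3S)-5,7-bis(benzyloxy)-2-[3,4-bis(benzyloxy)phenyl]-3,4-dihydro-2H-chromen-3-ol | O[C@H]1Cc2c(OCc3ccccc3)cc(OCc3ccccc3)cc2O[C@@H]1c1ccc(OCc2ccccc2)c(OCc2ccccc2)c1 | intermediate
3 | 3,4-bis(benzyloxy)benzyl chloride, 4-(chloromethyl)-1,2-bis(benzyloxy)benzene | ClCc1ccc(OCc2ccccc2)c(OCc2ccccc2)c1 | starting material
4 | allylmagnesium bromide | C=CC[Mg]Br | starting material
5 | 4-(but-3-en-1-yl)-1,2-bis(benzyloxy)benzene | C=CCCc1ccc(OCc2ccccc2)c(OCc2ccccc2)c1 | intermediate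
6 | crotonaldehyde, (E)-but-2-enal | C/C=C/C=O | starting material
7 | (E)-5-[3,4-bis(benzyloxy)phenyl]pent-2-enal | O=C/C=C/CCc1ccc(OCc2ccccc2)c(OCc2ccccc2)c1 | intermediate
8 | β-hydroxyacyl triazolium: the cis-2-(pentafluorophenyl)indeno-triazolo-oxazinium cation carrying the (3S)-5-[3,4-bis(benzyloxy)phenyl]-3-hydroxypentanoyl group on its carbene carbon (configuration of the catalyst unit not encoded in the SMILES) | O=C(C[C@@H](O)CCc1ccc(OCc2ccccc2)c(OCc2ccccc2)c1)c1[n+](-c2c(F)c(F)c(F)c(F)c2F)nc2n1C1c3ccccc3CC1OC2 | intermediate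
9 | hexa-O-benzylphylloflavan, (2R,3S)-5,7-bis(benzyloxy)-2-[3,4-bis(benzyloxy)phenyl]-3,4-dihydro-2H-chromen-3-yl (3S)-5-[3,4-bis(benzyloxy)phenyl]-3-hydroxypentanoate | O=C(C[C@@H](O)CCc1ccc(OCc2ccccc2)c(OCc2ccccc2)c1)O[C@H]1Cc2c(OCc3ccccc3)cc(OCc3ccccc3)cc2O[C@@H]1c1ccc(OCc2ccccc2)c(OCc2ccccc2)c1 | intermediate
10 | phylloflavan, (2R,3S)-2-(3,4-dihydroxyphenyl)-5,7-dihydroxy-3,4-dihydro-2H-chromen-3-yl (3S)-5-(3,4-dihydroxyphenyl)-3-hydroxypentanoate | O=C(C[C@@H](O)CCc1ccc(O)c(O)c1)O[C@H]1Cc2c(O)cc(O)cc2O[C@@H]1c1ccc(O)c(O)c1 | target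

**Totals and risks**
Total step count: 5. Longest linear sequence: 4 steps (3 → 5 → 7 → 9 → 10).

The three steps most likely to fail are steps 4, 5 and 1.

Step 4 is the new transformation and carries the most risk. Acyl transfer from 8 to the hindered alcohol 2 may be slower than cyclisation of 8 onto its own hydroxyl or acylation of the hydroxyl of 9. Redox by-products (the saturated and the unsaturated ester) and incomplete facial control are also possible. The fallback uses known chemistry only, sets out from 7 (together with 2) and comes back at 9: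
- Pinnick oxidation of 7 (NaClO2, NaH2PO4, 2-methylbut-2-ene, tBuOH/H2O) gives (E)-5-[3,4-bis(benzyloxy)phenyl]pent-2-enoic acid F1.
- Steglich esterification of F1 with 2 (EDC·HCl, DMAP, CH2Cl2) gives the tetra-O-benzylcatechin-3-yl (E)-5-[3,4-bis(benzyloxy)phenyl]pent-2-enoate F2.
- Copper-catalysed asymmetric conjugate borylation of F2 (CuCl, NaOtBu, (R)-1-[(S_p)-2-(diphenylphosphino)ferrocenyl]ethyldicyclohexylphosphine or its enantiomer, whichever gives 3S, B2pin2, MeOH, THF, rt) gives the (3S)-3-(pinacolboryl)pentanoate ester F3.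
- Oxidation of F3 in the same flask with NaBO3·4H2O proceeds with retention at carbon and gives 9.

Step 5 removes six benzyl groups from a product that is air-sensitive. Hydrogenolysis could stall at partly benzylated stages or open the benzylic C2–O bond of ring C. The fallback sets out from 9 and comes back at 10. It replaces reduction by Lewis-acid debenzylation with a cation scavenger (BCl3, pentamethylbenzene, CH2Cl2, −78 °C, MeOH quench), which cannot reduce the pyran ring; it makes no new compound (F0).

Step 1 can give C-benzylation of the phloroglucinol ring A, over- or under-alkylation, and therefore a modest yield of 2. The fallback sets out from 1 and comes back at 2: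
- Peracetylation (Ac2O, pyridine) gives (+)-catechin pentaacetate F4.
- One-pot deacetylative benzylation of the four aryl acetates (BnCl, NaH, DMF, H2O added slowly, 0 °C to rt) gives 3-O-acetyl-5,7,3',4'-tetra-O-benzylcatechin F5. Each phenoxide is released slowly and trapped at once, which suppresses C-alkylation.
- Methanolysis of the remaining alkyl acetate (K2CO3, MeOH/THF) returns 2.

**Further compounds**
F1 | step 4 | (E)-5-[3,4-bis(benzyloxy)phenyl]pent-2-enoic acid | OC(=O)/C=C/CCc1ccc(OCc2ccccc2)c(OCc2ccccc2)c1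
F2 | step 4 | (2R,3S)-5,7-bis(benzyloxy)-2-[3,4-bis(benzyloxy)phenyl]-3,4-dihydro-2H-chromen-3-yl (E)-5-[3,4-bis(benzyloxy)phenyl]pent-2-enoate | O=C(/C=C/CCc1ccc(OCc2ccccc2)c(OCc2ccccc2)c1)O[C@H]1Cc2c(OCc3ccccc3)cc(OCc3ccccc3)cc2O[C@@H]1c1ccc(OCc2ccccc2)c(OCc2ccccc2)c1
F3 | step 4 | (2R,3S)-5,7-bis(benzyloxy)-2-[3,4-bis(benzyloxy)phenyl]-3,4-dihydro-2H-chromen-3-yl (3S)-5-[3,4-bis(benzyloxy)phenyl]-3-(4,4,5,5-tetramethyl-1,3,2-dioxaborolan-2-yl)pentanoate | O=C(C[C@@H](B1OC(C)(C)C(C)(C)O1)CCc1ccc(OCc2ccccc2)c(OCc2ccccc2)c1)O[C@H]1Cc2c(OCc3ccccc3)cc(OCc3ccccc3)cc2O[C@@H]1c1ccc(OCc2ccccc2)c(OCc2ccccc2)c1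
F4 | step 1 | (+)-catechin pentaacetate, (2R,3S)-2-(3,4-diacetoxyphenyl)-3,4-dihydro-2H-chromene-3,5,7-triyl triacetate | CC(=O)O[C@H]1Cc2c(OC(C)=O)cc(OC(C)=O)cc2O[C@@H]1c1ccc(OC(C)=O)c(OC(C)=O)c1
F5 | step 1 | (2R,3S)-5,7-bis(benzyloxy)-2-[3,4-bis(benzyloxy)phenyl]-3,4-dihydro-2H-chromen-3-yl acetate | CC(=O)O[C@H]1Cc2c(OCc3ccccc3)cc(OCc3ccccc3)cc2O[C@@H]1c1ccc(OCc2ccccc2)c(OCc2ccccc2)c1
F0 | step 5 | none | none
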